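**Retrosynthetic overview**
1. Target 9 ⇐ dialdehyde 6: only the conjugated C3 aldehyde is reduced, with the C2 aldehyde masked in the same flask.
2. 6 ⇐ achiral bis-arylidene dialdehyde 4: catalytic enantioselective quinone-methide-type Friedel–Crafts closure (the lignan C2–C7′ bond). This sets C1; C2 follows as the trans isomer.
3. 4 ⇐ 2 × coniferaldehyde 1: phenoxyl-radical 8–8′ coupling to a bis-quinone methide, then double re-aromatisation.
4. Ring order: both aromatic rings come from 1; the only ring built is the central carbocycle (C1–C4/C4a/C8a), in step 2.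

Assumption: the target is taken as the open γ-hydroxy-aldehyde as drawn (its five-membered lactol is a ring–chain tautomer of the same compound); locants follow the target name (C1 carries the pendant aryl, C2 the sp3 CHO, C3=C4 is the alkene).

**Step 1**
Reactants: 1 coniferaldehyde (2 equiv)
Product: 4 (2E,3E)-2,3-bis[(4-hydroxy-3-methoxyphenyl)methylidene]butanedial, via bis-quinone methide 2 (not isolated), via mono-quinone methide 3 (not isolated)
Conditions: horseradish peroxidase (cat.), H2O2 (0.5 equiv, slow addition), acetone/phosphate buffer pH 6.5, rt; chromatography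
Reagents that add atoms: none
Why: Peroxidase-type oxidative phenol coupling (dehydrodimerisation of a hydroxycinnamaldehyde): one-electron oxidation and 8–8′ radical–radical coupling give 2, whose H8 and H8′ (α to CHO) are lost in two prototropic re-aromatisations through 3 to the conjugated (E,E)-diene, so no stereocentre remains; the 8–O–4′ and 8–5′ dimers that also form are separated.

**Step 2**
Reactants: 4 (2E,3E)-2,3-bis[(4-hydroxy-3-methoxyphenyl)methylidene]butanedial
Product: 6 (1S,2R)-7-hydroxy-1-(4-hydroxy-3-methoxyphenyl)-6-methoxy-1,2-dihydronaphthalene-2,3-dicarbaldehyde, via enol 5 (not isolated)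
Conditions: IDPi (confined BINOL-derived imidodiphosphorimidate, N-triflyl, 5 mol %; the enantiomer that gives 6), CHCl3 (0.02 M), 25→40 °C, dark, Ar; Et3N quench
Reagents that add atoms: none
Why: Proposed new method: the chiral acid protonates one push–pull enal of C2-symmetric 4, making that arm an O-protonated quinone methide whose benzylic carbon is attacked by C6 of the other guaiacyl ring (para to OMe) in a 6π-type Friedel–Crafts closure inside the chiral ion pair, which selects one helical conformer of the twisted diene and so sets C1, after which re-aromatisation gives enol 5 and C2 equilibrates under the acid to the more stable trans aldehyde; the closest known reaction types are the triflic-acid cyclisation of bis(benzylidene)succinates to trans-1-aryl-1,2-dihydronaphthalenes, acid-catalysed 6π-electrocyclisation of 2-acyl hexatrienes and chiral N-triflylphosphoramide/IDPi-catalysed Nazarov cyclisations; the sense of induction cannot be predicted and the catalyst enantiomer that proves to furnish 1S is the one used.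

**Step 3**
Reactants: 6 (1S,2R)-7-hydroxy-1-(4-hydroxy-3-methoxyphenyl)-6-methoxy-1,2-dihydronaphthalene-2,3-dicarbaldehyde
Product: 9 (1S,2R)-7-hydroxy-1-(4-hydroxy-3-methoxyphenyl)-3-(hydroxymethyl)-6-methoxy-1,2-dihydronaphthalene-2-carbaldehyde, via dimethyl acetal 7 (not isolated), via hydroxy acetal 8 (not isolated)
Conditions: CeCl3·7H2O (1 equiv), HC(OMe)3, MeOH, 0 °C→rt; NaBH4, −20 °C; then 0.5 M HCl, THF–H2O, 0 °C
Reagents that add atoms: water, O (becomes the carbonyl oxygen of the C2 aldehyde on acetal hydrolysis); trimethyl orthoformate, COC(OC)OC (its OMe groups are in 7 and 8 only, not in 9)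
Why: Luche-type chemoselective reduction: CeCl3/HC(OMe)3 acetalises only the non-conjugated C2 aldehyde (the C3 aldehyde is a deactivated phenylogous acid), NaBH4/CeCl3 then reduces the conjugated aldehyde 1,2 to the allylic alcohol and dilute acid unmasks the C2 aldehyde; no stereocentre is formed, C1 is not epimerisable and trans at C2 is the thermodynamic arrangement.

**Compound list**
1 | coniferaldehyde, (E)-3-(4-hydroxy-3-methoxyphenyl)prop-2-enal | COc1cc(/C=C/C=O)ccc1O | starting material
2 | 8,8′-coupled bis-quinone methide, 2,3-bis[(3-methoxy-4-oxocyclohexa-2,5-dien-1-ylidene)methyl]butanedial (rac/meso mixture, C8/C8′ not defined) | O=CC(C=C1C=CC(=O)C(OC)=C1)C(C=O)C=C1C=CC(=O)C(OC)=C1 | intermediate (not isolated)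
3 | mono-quinone methide, (3E)-3-[(4-hydroxy-3-methoxyphenyl)methylidene]-2-[(3-methoxy-4-oxocyclohexa-2,5-dien-1-ylidene)methyl]butanedial (racemic at C2) | O=CC(C=C1C=CC(=O)C(OC)=C1)/C(C=O)=C\c1ccc(O)c(OC)c1 | intermediate (not isolated)
4 | (2E,3E)-2,3-bis[(4-hydroxy-3-methoxyphenyl)methylidene]butanedial | O=C/C(=C/c1ccc(O)c(OC)c1)/C(C=O)=C\c1ccc(O)c(OC)c1 | intermediate (isolated)
5 | enol, (1S)-7-hydroxy-2-(hydroxymethylidene)-1-(4-hydroxy-3-methoxyphenyl)-6-methoxy-1,2-dihydronaphthalene-3-carbaldehyde | COc1cc([C@H]2c3cc(O)c(OC)cc3C=C(C=O)C2=CO)ccc1O | intermediate (not isolated)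
6 | (1S,2R)-7-hydroxy-1-(4-hydroxy-3-methoxyphenyl)-6-methoxy-1,2-dihydronaphthalene-2,3-dicarbaldehyde (1,2-trans) | COc1cc([C@H]2c3cc(O)c(OC)cc3C=C(C=O)[C@@H]2C=O)ccc1O | intermediate (isolated)
7 | dimethyl acetal, (1S,2R)-2-(dimethoxymethyl)-7-hydroxy-1-(4-hydroxy-3-methoxyphenyl)-6-methoxy-1,2-dihydronaphthalene-3-carbaldehyde | COc1cc([C@H]2c3cc(O)c(OC)cc3C=C(C=O)[C@@H]2C(OC)OC)ccc1O | intermediate (not isolated)
8 | hydroxy acetal, (1S,2R)-2-(dimethoxymethyl)-1-(4-hydroxy-3-methoxyphenyl)-3-(hydroxymethyl)-6-methoxy-1,2-dihydronaphthalen-7-ol | COc1cc([C@H]2c3cc(O)c(OC)cc3C=C(CO)[C@@H]2C(OC)OC)ccc1O | intermediate (not isolated)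
9 | (1S,2R)-7-hydroxy-1-(4-hydroxy-3-methoxyphenyl)-3-(hydroxymethyl)-6-methoxy-1,2-dihydronaphthalene-2-carbaldehyde (1,2-trans) | COc1cc([C@H]2c3cc(O)c(OC)cc3C=C(CO)[C@@H]2C=O)ccc1O | target

**Totals**
Total step count: 3. Longest linear sequence: 3 steps.

**Steps most likely to fail, with fallbacks**

Step 2 (asymmetric ring closure) is the least precedented. The acid may be too weak for the deactivated ring, or the ee may be low. Primary-amine iminium catalysts are avoided here because the 1,4-dialdehydes 4 and 6 would trap the amine by Paal–Knorr-type condensation. The fallback sets out from 4 and comes back at 6: 4 is cyclised without induction (TfOH 0.2 equiv, CH2Cl2–HFIP, 0 °C, the type of conditions used for bis(benzylidene)succinates) to the racemic trans-dialdehyde, that is 6 together with its (1R,2S)-enantiomer F5, and the racemate is resolved by preparative chiral SFC to give 6.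

Step 1 (radical coupling) will give the 8–8′ dimer only as a minor component of the dimer mixture, at a guess 10–20 %, beside the 8–O–4′ and 8–5′ dimers. The fallback sets out from 1 and comes back at 4, making the C8–C8′ bond by cross-coupling instead. Acetylation of 1 (Ac2O, pyridine) gives 4-O-acetylconiferaldehyde F1. Bromine addition (Br2, CH2Cl2, 0 °C) gives the 2,3-dibromo aldehyde F2, which loses HBr with Et3N in the same flask to the (Z)-α-bromo enal F3. Palladium-catalysed borylative homocoupling (B2pin2 0.55 equiv, Pd(dppf)Cl2, K3PO4, dioxane–H2O, 80 °C) joins two molecules of F3 with retention of alkene geometry to the diacetate F4. K2CO3/MeOH then removes both acetates to return 4.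

Step 3 (chemoselective reduction) can fail if the wrong aldehyde is reduced, or if acid unmasking damages the allylic alcohol or isomerises the β,γ-unsaturated aldehyde; 9 should be kept away from base and purified quickly. The fallback sets out from 4 and comes back at 9 by reducing before ring closure. Treating 4 with 0.3 equiv NaBH4 (CeCl3, MeOH–THF, −78 °C, unreacted 4 recycled) gives the mono-alcohol, hydroxy-enal F6. F6 has only one aldehyde and is ring-closed by chiral primary-amine iminium catalysis (9-amino-9-deoxy-epi-quinine, TFA, toluene, rt; pseudo-enantiomeric catalyst if the sense is opposite). This is an intramolecular Friedel–Crafts addition of the now non-deactivated guaiacyl ring to the β-carbon of the iminium ion, and hydrolysis gives 9 directly.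

**Further compounds**
F1 | step 1 | 4-O-acetylconiferaldehyde, (E)-3-(4-acetoxy-3-methoxyphenyl)prop-2-enal | CC(=O)Oc1ccc(/C=C/C=O)cc1OC
F2 | step 1 | 3-(4-acetoxy-3-methoxyphenyl)-2,3-dibromopropanal (racemic, diastereomers not defined) | CC(=O)Oc1ccc(C(Br)C(Br)C=O)cc1OC
F3 | step 1 | (Z)-3-(4-acetoxy-3-methoxyphenyl)-2-bromoprop-2-enal | CC(=O)Oc1ccc(/C=C(\Br)C=O)cc1OC
F4 | step 1 | (2E,3E)-2,3-bis[(4-acetoxy-3-methoxyphenyl)methylidene]butanedial | O=C/C(=C/c1ccc(OC(C)=O)c(OC)c1)/C(C=O)=C\c1ccc(OC(C)=O)c(OC)c1
F5 | step 2 | (1R,2S)-7-hydroxy-1-(4-hydroxy-3-methoxyphenyl)-6-methoxy-1,2-dihydronaphthalene-2,3-dicarbaldehyde (enantiomer of 6, formed with 6 as the racemate) | COc1cc([C@@H]2c3cc(O)c(OC)cc3C=C(C=O)[C@H]2C=O)ccc1O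
F6 | step 3 | (2E,3E)-3-(hydroxymethyl)-4-(4-hydroxy-3-methoxyphenyl)-2-[(4-hydroxy-3-methoxyphenyl)methylidene]but-3-enal | OC/C(=C/c1ccc(O)c(OC)c1)/C(C=O)=C\c1ccc(O)c(OC)c1
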